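**Retrosynthetic overview**

- Ring numbering used throughout: C1 carries the CH2 bridge, C2 and C3 carry Br, C4 and C5 carry OH, C6 carries Br. The strategy rests on C6–Br lying between C1 and C5–OH: excising C6 contracts each benzene ring to the ring C1–C5 of a cyclopentane-1,2-dione alkylated at its C3 (the future C1).
- Last disconnection: the C2–Br and C3–Br bonds, made by electrophilic bromination of bis(2-bromo-3,4-dihydroxyphenyl)methane 12 (C3 is ortho to the C4 hydroxyl, C2 is para to the C5 hydroxyl).
- Key disconnection: C5–C6 and C6–C1 in both rings at once. Dibromocarbene is inserted into the enol ether C1=C5 of the bis(silyl diosphenol) 6, and the ring-expanded bromo-enediones aromatise by tautomerism.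
- Compound 6 comes from two molecules of cyclopentane-1,2-dione joined through formaldehyde at their nucleophilic C3, then O-silylation. The carbene source 9 comes from phenylmercuric chloride and bromoform.
- Ring order: the two five-membered rings are bought, and both six-membered rings are formed together in step 4.

Key step: step 4

Remark on the chemistry: the target has no stereocentre and is achiral, so the request for a single enantiomer sets no stereochemical task. Cyclopentane-1,2-dione is used as its stable enol, 2-hydroxycyclopent-2-en-1-one, and formaldehyde as 37% aqueous solution.

**Route**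

Step 1
Reactants: 1 cyclopentane-1,2-dione (2.2 equiv), 2 formaldehyde (1.0 equiv)
Product: 5 3,3'-methylenebis(2-hydroxycyclopent-2-en-1-one), via Mannich base 3 (not isolated), via exo-methylene dione 4 (not isolated)
Conditions: 37% aq. CH2O, morpholine (0.2 equiv), AcOH (0.2 equiv), EtOH, 20 → 70 °C
Reagents that add atoms: none
Why: Tandem Mannich/elimination/Michael methylene bridging (Knoevenagel–Michael type, as with other enolised hydroxy-enones): the enol carbon C3 of the diosphenol, its known aminomethylation site, attacks the iminium ion, 3 loses morpholine to give enone 4, a second diosphenol adds at its C3, and both rings should re-enolise towards the substituted carbon.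

Step 2
Reactants: 5 3,3'-methylenebis(2-hydroxycyclopent-2-en-1-one)
Product: 6 3,3'-methylenebis[2-(tert-butyldimethylsilyloxy)cyclopent-2-en-1-one]
Conditions: TBSCl (2.5 equiv), imidazole (5 equiv), DMF, 0 → 20 °C
Reagents that add atoms: tert-butyldimethylsilyl chloride, CC(C)(C)[Si](C)(C)Cl
Why: O-silylation of the acidic enol hydroxyl of the predominant, more substituted diosphenol tautomer should fix the single C=C of each ring between the bridge carbon and the oxygenated carbon, and imidazole is too weak a base to silylate the ketone as a dienol ether.

Step 3
Reactants: 7 phenylmercuric chloride, 8 bromoform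
Product: 9 phenyl(tribromomethyl)mercury
Conditions: KOtBu (1.1 equiv), benzene, 0–5 °C; recrystallise, store cold and dark
Reagents that add atoms: none
Why: Seyferth reagent preparation: the tribromomethyl anion formed by deprotonation of bromoform should substitute chloride on mercury faster than it loses bromide at low temperature.

Step 4
Reactants: 6 3,3'-methylenebis[2-(tert-butyldimethylsilyloxy)cyclopent-2-en-1-one], 9 phenyl(tribromomethyl)mercury (3 equiv)
Product: 12 bis(2-bromo-3,4-dihydroxyphenyl)methane, via bis-cyclopropane adduct 10 (not isolated), via bis-enedione 11 (not isolated)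
Conditions: 9, benzene, 80 °C, Ar, dark; filter PhHgBr; then 48% aq. HBr, MeCN, 50 °C; aq. Na2S2O4 wash
Reagents that add atoms: none
Why: Proposed new method: thermolysis of 9 releases dibromocarbene without base, which should add [2+1] to the only C=C of each ring, the enol ether C1=C5 (target numbering), to give the bis(1-silyloxy-6,6-dibromobicyclo[3.1.0]hexan-2-one) 10; oxygen-assisted disrotatory cyclopropyl-to-allyl opening with loss of the endo bromide then cleaves the old C1–C5 bond, and loss of silicon leaves the 3-bromocyclohex-3-ene-1,2-dione 11, an isomer of the bromocatechol that reaches it by two enolisations without an oxidant. The closest known reactions are the dihalocarbene one-carbon ring expansion of cyclic silyl enol ethers to 2-halocycloalk-2-enones and the Ciamician–Dennstedt expansion of cyclopentadienes and indenes to haloarenes; new here is an enol ether conjugated to a ketone, used twice in one molecule, with aromatisation by tautomerism. Each benzene ring closes by ring expansion (cycloaddition forming C5–C6 and C6–C1, then 2π-electrocyclic opening) and not by cyclisation. No stereocentre appears in the product, and the cyclopropane stereocentres of 10 are erased on opening, so its diastereomer mixture is of no consequence. The step needs insertion only between the bridge-bearing C1 and the oxygenated C5, which is secured because the silyl enol ether places the single C=C of each ring there and the base-free carbene source leaves the ketone un-enolised, so no second alkene arises. The ketone lowers the nucleophilicity of the alkene, which is why the strongly electrophilic mercurial source is used in excess and why the acid stage is added to open any adduct that survives the heating.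

Step 5
Reactants: 12 bis(2-bromo-3,4-dihydroxyphenyl)methane
Product: 13 bis(2,3,6-tribromo-4,5-dihydroxyphenyl)methane (target)
Conditions: Br2 (4.4 equiv), AcOH, 20 °C, dark; then aq. NaHSO3
Reagents that add atoms: bromine, BrBr
Why: Electrophilic aromatic bromination should fill the two remaining C–H positions of each ring, C3 ortho to the C4 hydroxyl and C2 para to the C5 hydroxyl, and the bisulfite work-up should return any o-quinone formed by over-oxidation to the catechol.

**Compound list**

1 | cyclopentane-1,2-dione (handled as its enol, 2-hydroxycyclopent-2-en-1-one) | O=C1CCCC1=O | starting material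
2 | formaldehyde | C=O | starting material
3 | 2-hydroxy-3-(morpholin-4-ylmethyl)cyclopent-2-en-1-one (Mannich base) | O=C1CCC(CN2CCOCC2)=C1O | intermediate
4 | 3-methylidenecyclopentane-1,2-dione | C=C1CCC(=O)C1=O | intermediate
5 | 3,3'-methylenebis(2-hydroxycyclopent-2-en-1-one) | O=C1CCC(CC2=C(O)C(=O)CC2)=C1O | intermediate
6 | 3,3'-methylenebis[2-(tert-butyldimethylsilyloxy)cyclopent-2-en-1-one] | O=C1CCC(CC2=C(O[Si](C)(C)C(C)(C)C)C(=O)CC2)=C1O[Si](C)(C)C(C)(C)C | intermediate
7 | phenylmercuric chloride | Cl[Hg]c1ccccc1 | starting material
8 | bromoform | BrC(Br)Br | starting material
9 | phenyl(tribromomethyl)mercury | BrC(Br)(Br)[Hg]c1ccccc1 | intermediate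
10 | 5,5'-methylenebis[6,6-dibromo-1-(tert-butyldimethylsilyloxy)bicyclo[3.1.0]hexan-2-one], mixture of diastereomers | O=C1CCC2(CC34CCC(=O)C3(O[Si](C)(C)C(C)(C)C)C4(Br)Br)C(Br)(Br)C12O[Si](C)(C)C(C)(C)C | intermediate
11 | 4,4'-methylenebis(3-bromocyclohex-3-ene-1,2-dione) | O=C1CCC(CC2=C(Br)C(=O)C(=O)CC2)=C(Br)C1=O | intermediate
12 | bis(2-bromo-3,4-dihydroxyphenyl)methane, i.e. 4,4'-methylenebis(3-bromobenzene-1,2-diol) | Oc1ccc(Cc2ccc(O)c(O)c2Br)c(Br)c1O | intermediate
13 | bis(2,3,6-tribromo-4,5-dihydroxyphenyl)methane, i.e. 4,4'-methylenebis(3,5,6-tribromobenzene-1,2-diol) | Oc1c(O)c(Br)c(Cc2c(Br)c(O)c(O)c(Br)c2Br)c(Br)c1Br | target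

**Step count**

Total steps: 5. Longest linear sequence: 4 steps (1, 2, 4, 5); step 3 is the side branch that prepares the carbene source.

**Steps most likely to fail**

Step 4. Carbene transfer to the ketone-conjugated enol ether may be too slow, so the mercurial is consumed by the hydrogen bromide and phenols formed in the flask. The cyclopropane may also open by cleavage of the C–CBr2 bond rather than the shared bond, giving no ring expansion. The fallback gives up the ring expansion and uses known arene chemistry. It sets out from formaldehyde 2, which is condensed under acid (H2SO4, AcOH) with a large excess of veratrole, to suppress cyclotriveratrylene, and should give bis(3,4-dimethoxyphenyl)methane F1. Demethylation with BBr3 in CH2Cl2 should give bis(3,4-dihydroxyphenyl)methane F2. Exhaustive bromination with Br2 (about 6.5 equiv) in AcOH, with bisulfite work-up, should fill all three free positions of each ring and comes back to the route at target 13.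

Step 1. The exo-methylene dione may be intercepted by hetero-Diels–Alder dimerisation or O-alkylation, and the product may be hydroxymethylated again through its minor enol, leading to oligomers. The fallback builds the bridge on a simple ketone and adds the second oxygen afterwards. It sets out from formaldehyde 2, which with commercial 4-(cyclopent-1-en-1-yl)morpholine (2 equiv; Stork enamine alkylation, then aqueous acid hydrolysis) should give 2,2'-methylenebis(cyclopentan-1-one) F3. Riley oxidation of both α'-methylene groups with SeO2 in aqueous dioxane should then give the bis-1,2-dione, which enolises and comes back to the route at 5.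

Step 5. Bromine may oxidise the catechol rings to o-quinones, and ipso attack at C1, para to the C4 hydroxyl, may cleave the diarylmethane bridge. The fallback lowers the ring activation by masking the hydroxyls. It sets out from 12, which with MeI and K2CO3 in acetone should give bis(2-bromo-3,4-dimethoxyphenyl)methane F4. Bromination with Br2 and catalytic Fe in CHCl3 should give bis(2,3,6-tribromo-4,5-dimethoxyphenyl)methane F5. Demethylation with BBr3 in CH2Cl2 comes back to the route at target 13.

**Further compounds**

F1 | step 4 | bis(3,4-dimethoxyphenyl)methane | COc1ccc(Cc2ccc(OC)c(OC)c2)cc1OC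
F2 | step 4 | bis(3,4-dihydroxyphenyl)methane | Oc1ccc(Cc2ccc(O)c(O)c2)cc1O
F3 | step 1 | 2,2'-methylenebis(cyclopentan-1-one) | O=C1CCCC1CC1CCCC1=O
F4 | step 5 | bis(2-bromo-3,4-dimethoxyphenyl)methane | COc1ccc(Cc2ccc(OC)c(OC)c2Br)c(Br)c1OC
F5 | step 5 | bis(2,3,6-tribromo-4,5-dimethoxyphenyl)methane | COc1c(OC)c(Br)c(Cc2c(Br)c(OC)c(OC)c(Br)c2Br)c(Br)c1Br
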